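**Retrosynthetic overview**
- Target hydroquinone ⇐ one-pot CAN oxidation / dithionite reduction of a dimethoxyarene, C12-OPMB macrolactam; the C7 carbamate goes on just before.
- 19-Membered lactam (last ring formed) ⇐ intramolecular Cu-catalysed N-arylation of a (2E,4Z)-dienamide by an aryl bromide.
- Dienamide ⇐ Sonogashira coupling / Z-selective enyne reduction (C3–C4), syn-propargylation (C6–C7), cross-metathesis with methacrolein (C8=C9).
- C9–C15 aryl segment ⇐ bis-O-methylation of the diol obtained when a pyranose lactol is opened by an aryllithium from a symmetric dibromoarene; the pyran ring oxygen and the anomeric carbon become C11-OMe and C15.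
- Key step: Achmatowicz oxidative ring expansion of a furfural-derived furyl carbinol. The temporary pyranone (first ring formed, step 2; opened in step 9) relays C11 to C14 (cuprate) and C12 (thermodynamic reduction). The benzene ring is bought.

Assumption: ansamycin numbering (C1 = amide carbonyl, C15 = benzylic carbon) is used for positions; the SMILES is read as 2E,4Z,8E and 6S,7R,10S,11R,12S,14S,15R; reagent solutions made fresh in the flask (Brown crotylborane, Me2CuLi, Bu3SnLi) count as reagents, not steps.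

**Route**

Step 1
Reactants: 1 furfural
Product: 2 (1R,2S)-1-(furan-2-yl)-2-methylbut-3-en-1-ol
Conditions: (Z)-crotyl-B(Ipc)2 [cis-but-2-ene, n-BuLi, KOt-Bu, THF, −78 to −45 °C; (+)-Ipc2BOMe; BF3·OEt2], then 1, −78 °C, 4 h; NaOH, H2O2, 0 °C to rt
Reagents that add atoms: (Z)-crotyldiisopinocampheylborane (made in the flask from cis-but-2-ene, C/C=C\C), C/C=C\CB([C@H]1C[C@H]2C[C@@H]([C@@H]1C)C2(C)C)[C@H]1C[C@H]2C[C@@H]([C@@H]1C)C2(C)C
Why: Brown asymmetric crotylboration, in which the (Z)-crotyl group reacts through a closed chair transition state to give the syn adduct and the (−)-α-pinene-derived Ipc groups direct attack to the Re face of the aldehyde, setting C11 (R) and C10 (S).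

Step 2
Reactants: 2 (1R,2S)-1-(furan-2-yl)-2-methylbut-3-en-1-ol
Product: 3 (2R)-2-[(2S)-but-3-en-2-yl]-6-hydroxy-2H-pyran-3(6H)-one (anomer mixture)
Conditions: NBS (1.05 equiv), NaHCO3, NaOAc, THF/H2O 4:1, 0 °C, 30 min
Reagents that add atoms: water, O
Why: Achmatowicz rearrangement (key step), in which NBS/water oxidises the electron-rich furan far faster than the monosubstituted alkene, breaking its aromaticity to a cis-enedione that recloses on the C11 hydroxyl to the pyranone hemiacetal without touching C10 or C11.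

Step 3
Reactants: 3 (2R)-2-[(2S)-but-3-en-2-yl]-6-hydroxy-2H-pyran-3(6H)-one
Product: 4 (2R,6S)-2-[(2S)-but-3-en-2-yl]-6-(propan-2-yloxy)-2H-pyran-3(6H)-one
Conditions: HC(Oi-Pr)3 (3 equiv), BF3·OEt2 (10 mol%), CH2Cl2, −20 to 0 °C; chromatography, minor cis anomer re-equilibrated
Reagents that add atoms: triisopropyl orthoformate, CC(C)OC(OC(C)C)OC(C)C
Why: acid-catalysed acetal exchange through the ring oxocarbenium ion under thermodynamic control, where the anomeric effect places the isopropoxy group pseudo-axial and therefore trans to the C11 side chain (expected about 5:1).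

Step 4
Reactants: 4 (2R,6S)-2-[(2S)-but-3-en-2-yl]-6-(propan-2-yloxy)-2H-pyran-3(6H)-one
Product: 5 (2R,5S,6S)-2-[(2S)-but-3-en-2-yl]-5-methyl-6-(propan-2-yloxy)oxan-3-one
Conditions: Me2CuLi (1.5 equiv, from CuI and MeLi), Et2O, −78 °C, 1 h; NH4Cl (aq)
Reagents that add atoms: lithium dimethylcuprate, [Li+].C[Cu-]C
Why: Gilman conjugate addition to the enone, with axial attack anti to the pseudo-axial anomeric isopropoxy group setting C14 (S) cis to the C11 side chain, while the regiodefined C12–C13 enolate leaves C11 untouched on protonation.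

Step 5
Reactants: 5 (2R,5S,6S)-2-[(2S)-but-3-en-2-yl]-5-methyl-6-(propan-2-yloxy)oxan-3-one
Product: 6 (2R,3S,5S,6S)-2-[(2S)-but-3-en-2-yl]-5-methyl-6-(propan-2-yloxy)oxan-3-ol
Conditions: Al(Oi-Pr)3 (0.5 equiv), i-PrOH, 82 °C, sealed (acetone retained), 24 h
Reagents that add atoms: none
Why: Meerwein–Ponndorf–Verley reduction run under reversible (Oppenauer-equilibrating) conditions gives the thermodynamic equatorial C12 alcohol (S), trans to the C11 chain, because the axial epimer suffers a 1,3-diaxial clash with the axial C14 methyl that makes kinetic hydride reagents unselective, and the isopropyl acetal makes alkoxide exchange degenerate.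

Step 6
Reactants: 6 (2R,3S,5S,6S)-2-[(2S)-but-3-en-2-yl]-5-methyl-6-(propan-2-yloxy)oxan-3-ol
Product: 7 (2R,3S,5S,6S)-2-[(2S)-but-3-en-2-yl]-3-[(4-methoxybenzyl)oxy]-5-methyl-6-(propan-2-yloxy)oxane
Conditions: NaH, PMBCl, Bu4NI (cat.), DMF, 0 °C to rt
Reagents that add atoms: 4-methoxybenzyl chloride, COc1ccc(CCl)cc1
Why: Williamson etherification of the only hydroxyl, the PMB group being chosen because it survives aryllithium, NaH/MeI, metathesis, Pd and Cu steps and is removed by CAN in the final oxidation.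

Step 7
Reactants: 7 (2R,3S,5S,6S)-2-[(2S)-but-3-en-2-yl]-3-[(4-methoxybenzyl)oxy]-5-methyl-6-(propan-2-yloxy)oxane
Product: 8 (3S,5S,6R)-6-[(2S)-but-3-en-2-yl]-5-[(4-methoxybenzyl)oxy]-3-methyloxan-2-ol (anomer mixture)
Conditions: 1 M HCl/THF 1:3, 40 °C, 3 h
Reagents that add atoms: water, O
Why: acid hydrolysis of the glycosidic acetal (fast because C14 carries no electron-withdrawing oxygen) unmasks C15 as a lactol while the PMB ether, the alkene and the ring stereocentres are stable.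

Step 8
Reactants: 9 2,6-dibromo-4-methoxyphenol
Product: 10 1,3-dibromo-2,5-dimethoxybenzene
Conditions: MeI, K2CO3, acetone, reflux, 6 h
Reagents that add atoms: iodomethane, CI
Why: Williamson O-methylation of the phenol gives the symmetric dibromide whose two bromines later serve the C15–aryl bond and the ring-closing C–N bond.

Step 9
Reactants: 8 (3S,5S,6R)-6-[(2S)-but-3-en-2-yl]-5-[(4-methoxybenzyl)oxy]-3-methyloxan-2-ol; 10 1,3-dibromo-2,5-dimethoxybenzene
Product: 12 (1R,2S,4S,5R,6S)-1-(3-bromo-2,5-dimethoxyphenyl)-4-[(4-methoxybenzyl)oxy]-2,6-dimethyloct-7-ene-1,5-diol, via aryllithium 11 (not isolated)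
Conditions: 10 (2.6 equiv), n-BuLi (2.5 equiv), THF, −78 °C, 20 min; add 8, −78 to −30 °C, 2 h; NH4Cl (aq)
Reagents that add atoms: none
Why: mono bromine–lithium exchange breaks the symmetry of the dibromide, and the aryllithium (one equivalent deprotonates the lactol, the next adds to the ring-opened aldehyde) attacks under Felkin–Anh control by the C14 methyl to give the 14,15-syn carbinol with C15 (R), expected about 3–4:1 with separable epimers, the second bromine being kept for the ring closure.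

Step 10
Reactants: 12 (1R,2S,4S,5R,6S)-1-(3-bromo-2,5-dimethoxyphenyl)-4-[(4-methoxybenzyl)oxy]-2,6-dimethyloct-7-ene-1,5-diol
Product: 13 1-bromo-3-[(1R,2S,4S,5R,6S)-1,5-dimethoxy-4-[(4-methoxybenzyl)oxy]-2,6-dimethyloct-7-en-1-yl]-2,5-dimethoxybenzene
Conditions: NaH (4 equiv), MeI (6 equiv), THF/DMF 4:1, 0 °C to rt
Reagents that add atoms: iodomethane, CI
Why: double Williamson methylation of the two free hydroxyls (the former pyran ring oxygen at C11 and the new benzylic alcohol at C15) installs both methyl ethers of the target at once while C12 stays differentiated as its PMB ether.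

Step 11
Reactants: 13 1-bromo-3-[(1R,2S,4S,5R,6S)-1,5-dimethoxy-4-[(4-methoxybenzyl)oxy]-2,6-dimethyloct-7-en-1-yl]-2,5-dimethoxybenzene
Product: 14 (2E,4S,5R,6S,8S,9R)-9-(3-bromo-2,5-dimethoxyphenyl)-5,9-dimethoxy-6-[(4-methoxybenzyl)oxy]-2,4,8-trimethylnon-2-enal
Conditions: methacrolein (15 equiv), Hoveyda–Grubbs II (10 mol%), CH2Cl2, 40 °C, 24 h
Reagents that add atoms: methacrolein, CC(=C)C=O
Why: olefin cross-metathesis of the terminal alkene with the electron-poor 1,1-disubstituted partner gives the thermodynamically preferred (E)-trisubstituted enal (C8=C9) without touching the C10 stereocentre.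

Step 12
Reactants: 15 but-3-yn-2-ol
Product: 16 but-3-yn-2-yl methanesulfonate
Conditions: MsCl, Et3N, CH2Cl2, −78 to 0 °C
Reagents that add atoms: methanesulfonyl chloride, CS(Cl)(=O)=O
Why: O-sulfonylation with retention gives the propargylic leaving group needed for the SN2′ step.

Step 13
Reactants: 16 but-3-yn-2-yl methanesulfonate
Product: 17 tributyl(buta-1,2-dien-1-yl)stannane
Conditions: Bu3SnH, LDA, THF, 0 °C; CuBr·SMe2, −78 °C; then 16, −78 °C, 30 min
Reagents that add atoms: tributyltin hydride, CCCC[SnH](CCCC)CCCC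
Why: anti SN2′ displacement of the propargylic mesylate by the stannylcuprate converts the carbinol stereocentre into the axial chirality of the allenylstannane.

Step 14
Reactants: 14 (2E,4S,5R,6S,8S,9R)-9-(3-bromo-2,5-dimethoxyphenyl)-5,9-dimethoxy-6-[(4-methoxybenzyl)oxy]-2,4,8-trimethylnon-2-enal; 17 tributyl(buta-1,2-dien-1-yl)stannane
Product: 18 (3S,4R,5E,7S,8R,9S,11S,12R)-12-(3-bromo-2,5-dimethoxyphenyl)-8,12-dimethoxy-9-[(4-methoxybenzyl)oxy]-3,5,7,11-tetramethyldodec-5-en-1-yn-4-ol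
Conditions: 17 (1.5 equiv; the enantiomer that gives the drawn configuration of 18), BF3·OEt2 (2 equiv), CH2Cl2, −78 °C, 2 h; NaHCO3 (aq)
Reagents that add atoms: none
Why: Marshall propargylation, a BF3-promoted anti-SE2′ addition through an open transition state that gives the syn homopropargylic alcohol, the allene axis fixing C6 (S) and the syn preference fixing C7 (R) under reagent control because the enal has no nearby stereocentre.

Step 15
Reactants: 19 diethyl 2-methylmalonate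
Product: 20 diethyl 2-(diiodomethyl)-2-methylmalonate
Conditions: NaH, CHI3, Et2O, reflux, 24 h
Reagents that add atoms: iodoform, IC(I)I
Why: C-alkylation of the malonate enolate by iodoform (via diiodocarbene or direct substitution) gives the diiodomethyl compound.

Step 16
Reactants: 20 diethyl 2-(diiodomethyl)-2-methylmalonate
Product: 21 (E)-3-iodo-2-methylprop-2-enoic acid
Conditions: KOH, EtOH/H2O 3:1, reflux, 24 h; then HCl (aq) to pH 2
Reagents that add atoms: potassium hydroxide, [K+].[OH-]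
Why: saponification followed by decarboxylative elimination of iodide (Grob-type fragmentation) gives the thermodynamically preferred (E)-β-iodoacrylic acid.

Step 17
Reactants: 21 (E)-3-iodo-2-methylprop-2-enoic acid
Product: 23 (E)-3-iodo-2-methylprop-2-enamide, via acid chloride 22 (not isolated)
Conditions: (COCl)2, DMF (cat.), CH2Cl2, 0 °C to rt; evaporate; NH3 (0.5 M in dioxane), 0 °C
Reagents that add atoms: ammonia, N
Why: acyl chloride formation and aminolysis give the primary amide with the (E)-vinyl iodide unchanged.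

Step 18
Reactants: 18 (3S,4R,5E,7S,8R,9S,11S,12R)-12-(3-bromo-2,5-dimethoxyphenyl)-8,12-dimethoxy-9-[(4-methoxybenzyl)oxy]-3,5,7,11-tetramethyldodec-5-en-1-yn-4-ol; 23 (E)-3-iodo-2-methylprop-2-enamide
Product: 24 (2E,6S,7R,8E,10S,11R,12S,14S,15R)-15-(3-bromo-2,5-dimethoxyphenyl)-7-hydroxy-11,15-dimethoxy-12-[(4-methoxybenzyl)oxy]-2,6,8,10,14-pentamethylpentadeca-2,8-dien-4-ynamide
Conditions: PdCl2(PPh3)2 (5 mol%), CuI (10 mol%), Et3N, THF, rt, 4 h
Reagents that add atoms: none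
Why: Sonogashira coupling, in which oxidative addition to the vinyl iodide at room temperature proceeds with retention of the (E) geometry and is much faster than to the hindered electron-rich aryl bromide.

Step 19
Reactants: 24 (2E,6S,7R,8E,10S,11R,12S,14S,15R)-15-(3-bromo-2,5-dimethoxyphenyl)-7-hydroxy-11,15-dimethoxy-12-[(4-methoxybenzyl)oxy]-2,6,8,10,14-pentamethylpentadeca-2,8-dien-4-ynamide
Product: 25 (2E,4Z,6S,7R,8E,10S,11R,12S,14S,15R)-15-(3-bromo-2,5-dimethoxyphenyl)-7-hydroxy-11,15-dimethoxy-12-[(4-methoxybenzyl)oxy]-2,6,8,10,14-pentamethylpentadeca-2,4,8-trienamide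
Conditions: Zn(Cu/Ag), MeOH/H2O/dioxane 2:2:1, 45 °C, 12 h
Reagents that add atoms: none
Why: Boland semi-reduction of the conjugated enyne delivers two hydrogens syn to give the (4Z)-alkene without over-reduction and leaves the aryl bromide, the PMB ether and the isolated trisubstituted alkene intact.

Step 20
Reactants: 25 (2E,4Z,6S,7R,8E,10S,11R,12S,14S,15R)-15-(3-bromo-2,5-dimethoxyphenyl)-7-hydroxy-11,15-dimethoxy-12-[(4-methoxybenzyl)oxy]-2,6,8,10,14-pentamethylpentadeca-2,4,8-trienamide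
Product: 26 (4E,6Z,8S,9R,10E,12S,13R,14S,16S,17R)-9-hydroxy-13,17,20,22-tetramethoxy-14-[(4-methoxybenzyl)oxy]-4,8,10,12,16-pentamethyl-2-azabicyclo[16.3.1]docosa-1(21),4,6,10,18(22),19-hexaen-3-one
Conditions: CuI (50 mol%), N,N′-dimethylethylenediamine (1 equiv), K2CO3 (3 equiv), toluene (2 mM), 100 °C, 36 h
Reagents that add atoms: none
Why: intramolecular Goldberg (copper-catalysed Ullmann-type) N-arylation of the primary dienamide by the aryl bromide closes the 19-membered lactam, the amide being arylated in preference to the free C7 hydroxyl and the (2E,4Z)-diene surviving these conditions.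

Step 21
Reactants: 26 (4E,6Z,8S,9R,10E,12S,13R,14S,16S,17R)-9-hydroxy-13,17,20,22-tetramethoxy-14-[(4-methoxybenzyl)oxy]-4,8,10,12,16-pentamethyl-2-azabicyclo[16.3.1]docosa-1(21),4,6,10,18(22),19-hexaen-3-one
Product: 28 (4E,6Z,8S,9R,10E,12S,13R,14S,16S,17R)-13,17,20,22-tetramethoxy-14-[(4-methoxybenzyl)oxy]-4,8,10,12,16-pentamethyl-3-oxo-2-azabicyclo[16.3.1]docosa-1(21),4,6,10,18(22),19-hexaen-9-yl carbamate, via trichloroacetyl carbamate 27 (not isolated)
Conditions: Cl3CC(O)NCO, CH2Cl2, 0 °C, 30 min; then K2CO3 (cat.), MeOH, rt, 1 h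
Reagents that add atoms: trichloroacetyl isocyanate, O=C=NC(=O)C(Cl)(Cl)Cl
Why: the only free hydroxyl (C7) adds to the isocyanate and methanolysis of the trichloroacetyl group leaves the primary carbamate with retention at C7.

Step 22
Reactants: 28 (4E,6Z,8S,9R,10E,12S,13R,14S,16S,17R)-13,17,20,22-tetramethoxy-14-[(4-methoxybenzyl)oxy]-4,8,10,12,16-pentamethyl-3-oxo-2-azabicyclo[16.3.1]docosa-1(21),4,6,10,18(22),19-hexaen-9-yl carbamate
Product: 30 (4E,6Z,8S,9R,10E,12S,13R,14S,16S,17R)-14,20,22-trihydroxy-13,17-dimethoxy-4,8,10,12,16-pentamethyl-3-oxo-2-azabicyclo[16.3.1]docosa-1(21),4,6,10,18(22),19-hexaen-9-yl carbamate, via quinone 29 (not isolated)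
Conditions: CAN (6 equiv), MeCN/H2O 4:1, 0 °C, 20 min; extract into EtOAc; shake with Na2S2O4 (aq), rt, under Ar
Reagents that add atoms: water, O
Why: cerium(IV) oxidative demethylation of the 1,4-dimethoxyarene to the p-quinone with simultaneous oxidative cleavage of the C12 PMB ether, followed by dithionite reduction of the quinone to the hydroquinone, with no stereocentre involved.

**Compound list**

1 | furfural (furan-2-carbaldehyde) | O=Cc1ccco1 | starting material
2 | (1R,2S)-1-(furan-2-yl)-2-methylbut-3-en-1-ol | O[C@@H](c1ccco1)[C@@H](C)C=C | intermediate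
3 | (2R)-2-[(2S)-but-3-en-2-yl]-6-hydroxy-2H-pyran-3(6H)-one (anomer mixture at C6) | O=C1C=CC(O)O[C@@H]1[C@@H](C)C=C | intermediate
4 | (2R,6S)-2-[(2S)-but-3-en-2-yl]-6-(propan-2-yloxy)-2H-pyran-3(6H)-one (2,6-trans) | O=C1C=C[C@@H](OC(C)C)O[C@@H]1[C@@H](C)C=C | intermediate
5 | (2R,5S,6S)-2-[(2S)-but-3-en-2-yl]-5-methyl-6-(propan-2-yloxy)oxan-3-one | O=C1C[C@H](C)[C@@H](OC(C)C)O[C@@H]1[C@@H](C)C=C | intermediate
6 | (2R,3S,5S,6S)-2-[(2S)-but-3-en-2-yl]-5-methyl-6-(propan-2-yloxy)oxan-3-ol | O[C@H]1C[C@H](C)[C@@H](OC(C)C)O[C@@H]1[C@@H](C)C=C | intermediate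
7 | (2R,3S,5S,6S)-2-[(2S)-but-3-en-2-yl]-3-[(4-methoxybenzyl)oxy]-5-methyl-6-(propan-2-yloxy)oxane | COc1ccc(CO[C@H]2C[C@H](C)[C@@H](OC(C)C)O[C@@H]2[C@@H](C)C=C)cc1 | intermediate
8 | (3S,5S,6R)-6-[(2S)-but-3-en-2-yl]-5-[(4-methoxybenzyl)oxy]-3-methyloxan-2-ol (anomer mixture at C2) | COc1ccc(CO[C@H]2C[C@H](C)C(O)O[C@@H]2[C@@H](C)C=C)cc1 | intermediate
9 | 2,6-dibromo-4-methoxyphenol | COc1cc(Br)c(O)c(Br)c1 | starting material
10 | 1,3-dibromo-2,5-dimethoxybenzene | COc1cc(Br)c(OC)c(Br)c1 | intermediate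
11 | (3-bromo-2,5-dimethoxyphenyl)lithium | [Li]c1cc(OC)cc(Br)c1OC | intermediate
12 | (1R,2S,4S,5R,6S)-1-(3-bromo-2,5-dimethoxyphenyl)-4-[(4-methoxybenzyl)oxy]-2,6-dimethyloct-7-ene-1,5-diol | C=C[C@H](C)[C@@H](O)[C@@H](OCc1ccc(OC)cc1)C[C@H](C)[C@@H](O)c1cc(OC)cc(Br)c1OC | intermediate
13 | 1-bromo-3-[(1R,2S,4S,5R,6S)-1,5-dimethoxy-4-[(4-methoxybenzyl)oxy]-2,6-dimethyloct-7-en-1-yl]-2,5-dimethoxybenzene | C=C[C@H](C)[C@@H](OC)[C@@H](OCc1ccc(OC)cc1)C[C@H](C)[C@@H](OC)c1cc(OC)cc(Br)c1OC | intermediate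
14 | (2E,4S,5R,6S,8S,9R)-9-(3-bromo-2,5-dimethoxyphenyl)-5,9-dimethoxy-6-[(4-methoxybenzyl)oxy]-2,4,8-trimethylnon-2-enal | O=C/C(C)=C/[C@H](C)[C@@H](OC)[C@@H](OCc1ccc(OC)cc1)C[C@H](C)[C@@H](OC)c1cc(OC)cc(Br)c1OC | intermediate
15 | but-3-yn-2-ol (as the single enantiomer that leads to 18; the structures of 15–17 are written without stereodescriptors) | C#CC(C)O | starting material
16 | but-3-yn-2-yl methanesulfonate | C#CC(C)OS(C)(=O)=O | intermediate
17 | tributyl(buta-1,2-dien-1-yl)stannane | CCCC[Sn](CCCC)(CCCC)C([H])=C=C([H])C | intermediate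
18 | (3S,4R,5E,7S,8R,9S,11S,12R)-12-(3-bromo-2,5-dimethoxyphenyl)-8,12-dimethoxy-9-[(4-methoxybenzyl)oxy]-3,5,7,11-tetramethyldodec-5-en-1-yn-4-ol | C#C[C@H](C)[C@@H](O)/C(C)=C/[C@H](C)[C@@H](OC)[C@@H](OCc1ccc(OC)cc1)C[C@H](C)[C@@H](OC)c1cc(OC)cc(Br)c1OC | intermediate
19 | diethyl 2-methylmalonate | CCOC(=O)C(C)C(=O)OCC | starting material
20 | diethyl 2-(diiodomethyl)-2-methylmalonate | CCOC(=O)C(C)(C(I)I)C(=O)OCC | intermediate
21 | (E)-3-iodo-2-methylprop-2-enoic acid | OC(=O)/C(C)=C/I | intermediate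
22 | (E)-3-iodo-2-methylprop-2-enoyl chloride | ClC(=O)/C(C)=C/I | intermediate
23 | (E)-3-iodo-2-methylprop-2-enamide | NC(=O)/C(C)=C/I | intermediate
24 | (2E,6S,7R,8E,10S,11R,12S,14S,15R)-15-(3-bromo-2,5-dimethoxyphenyl)-7-hydroxy-11,15-dimethoxy-12-[(4-methoxybenzyl)oxy]-2,6,8,10,14-pentamethylpentadeca-2,8-dien-4-ynamide | NC(=O)/C(C)=C/C#C[C@H](C)[C@@H](O)/C(C)=C/[C@H](C)[C@@H](OC)[C@@H](OCc1ccc(OC)cc1)C[C@H](C)[C@@H](OC)c1cc(OC)cc(Br)c1OC | intermediate
25 | (2E,4Z,6S,7R,8E,10S,11R,12S,14S,15R)-15-(3-bromo-2,5-dimethoxyphenyl)-7-hydroxy-11,15-dimethoxy-12-[(4-methoxybenzyl)oxy]-2,6,8,10,14-pentamethylpentadeca-2,4,8-trienamide | NC(=O)/C(C)=C/C=C\[C@H](C)[C@@H](O)/C(C)=C/[C@H](C)[C@@H](OC)[C@@H](OCc1ccc(OC)cc1)C[C@H](C)[C@@H](OC)c1cc(OC)cc(Br)c1OC | intermediate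
26 | (4E,6Z,8S,9R,10E,12S,13R,14S,16S,17R)-9-hydroxy-13,17,20,22-tetramethoxy-14-[(4-methoxybenzyl)oxy]-4,8,10,12,16-pentamethyl-2-azabicyclo[16.3.1]docosa-1(21),4,6,10,18(22),19-hexaen-3-one | CO[C@@H]1[C@@H](C)/C=C(\C)[C@H](O)[C@@H](C)/C=C\C=C(/C)C(=O)Nc2cc(OC)cc(c2OC)[C@H](OC)[C@@H](C)C[C@@H]1OCc3ccc(OC)cc3 | intermediate
27 | N-trichloroacetyl carbamate of 26 at the C7 oxygen (ring position 9) | CO[C@@H]1[C@@H](C)/C=C(\C)[C@H](OC(=O)NC(=O)C(Cl)(Cl)Cl)[C@@H](C)/C=C\C=C(/C)C(=O)Nc2cc(OC)cc(c2OC)[C@H](OC)[C@@H](C)C[C@@H]1OCc3ccc(OC)cc3 | intermediate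
28 | (4E,6Z,8S,9R,10E,12S,13R,14S,16S,17R)-13,17,20,22-tetramethoxy-14-[(4-methoxybenzyl)oxy]-4,8,10,12,16-pentamethyl-3-oxo-2-azabicyclo[16.3.1]docosa-1(21),4,6,10,18(22),19-hexaen-9-yl carbamate | CO[C@@H]1[C@@H](C)/C=C(\C)[C@H](OC(N)=O)[C@@H](C)/C=C\C=C(/C)C(=O)Nc2cc(OC)cc(c2OC)[C@H](OC)[C@@H](C)C[C@@H]1OCc3ccc(OC)cc3 | intermediate
29 | (4E,6Z,8S,9R,10E,12S,13R,14S,16S,17R)-14-hydroxy-13,17-dimethoxy-4,8,10,12,16-pentamethyl-3,20,22-trioxo-2-azabicyclo[16.3.1]docosa-1(21),4,6,10,18-pentaen-9-yl carbamate (the quinone) | CO[C@@H]1[C@@H](C)/C=C(\C)[C@H](OC(N)=O)[C@@H](C)/C=C\C=C(/C)C(=O)NC2=CC(=O)C=C(C2=O)[C@H](OC)[C@@H](C)C[C@@H]1O | intermediate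
30 | (4E,6Z,8S,9R,10E,12S,13R,14S,16S,17R)-14,20,22-trihydroxy-13,17-dimethoxy-4,8,10,12,16-pentamethyl-3-oxo-2-azabicyclo[16.3.1]docosa-1(21),4,6,10,18(22),19-hexaen-9-yl carbamate (CNP0548031.1) | CO[C@@H]1[C@@H](C)/C=C(\C)[C@H](OC(N)=O)[C@@H](C)/C=C\C=C(/C)C(=O)Nc2cc(O)cc(c2O)[C@H](OC)[C@@H](C)C[C@@H]1O | target

**Step count and risks**

Total step count: 22. Longest linear sequence: 16 steps (steps 1–7, 9–11, 14, 18–22, from furfural).

Steps most likely to fail:

Step 9 (C15 configuration). Control by a single α-methyl group may give only about 3:1. Fallback: set out from lactol 8 and oxidise it (TEMPO cat., PhI(OAc)2, CH2Cl2) to the δ-lactone (3S,5S,6R)-6-[(2S)-but-3-en-2-yl]-5-[(4-methoxybenzyl)oxy]-3-methyloxan-2-one F1. Add one equivalent of aryllithium 11 at −78 °C to obtain the aryl ketone (2S,4S,5R,6S)-1-(3-bromo-2,5-dimethoxyphenyl)-5-hydroxy-4-[(4-methoxybenzyl)oxy]-2,6-dimethyloct-7-en-1-one F2. Then set C15 by reagent control with Me-CBS (of the enantiomeric series that gives the 15R alcohol) and catecholborane (toluene, −78 °C), which comes back to the route at diol 12.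

Step 11 (cross-metathesis). The allylically branched terminal alkene may react sluggishly with methacrolein. Fallback: set out from 13 and cleave the vinyl group (OsO4 cat., NaIO4, 2,6-lutidine, dioxane/H2O) to the aldehyde (2R,3R,4S,6S,7R)-7-(3-bromo-2,5-dimethoxyphenyl)-3,7-dimethoxy-4-[(4-methoxybenzyl)oxy]-2,6-dimethylheptanal F3. Olefinate it with the stabilised ylide 2-(triphenylphosphoranylidene)propanal (toluene, 80 °C, E-selective Wittig), which comes back to the route at enal 14.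

Step 14 (syn-propargylation). The syn preference of the BF3-promoted allenylstannane addition is less certain for an enal than for branched saturated aldehydes. Fallback: set out from enal 14 and use the anti-selective indium variant instead. (R)-But-3-yn-2-yl methanesulfonate F4 (from (R)-but-3-yn-2-ol under the conditions of step 12) with Pd(OAc)2/PPh3 and InI in THF/HMPA gives the anti alcohol (3S,4S,5E,7S,8R,9S,11S,12R)-12-(3-bromo-2,5-dimethoxyphenyl)-8,12-dimethoxy-9-[(4-methoxybenzyl)oxy]-3,5,7,11-tetramethyldodec-5-en-1-yn-4-ol F5. Mitsunobu inversion at C7 (4-nitrobenzoic acid, PPh3, DIAD, toluene, 0 °C) gives (3S,4R,5E,7S,8R,9S,11S,12R)-12-(3-bromo-2,5-dimethoxyphenyl)-8,12-dimethoxy-9-[(4-methoxybenzyl)oxy]-3,5,7,11-tetramethyldodec-5-en-1-yn-4-yl 4-nitrobenzoate F6. Methanolysis (K2CO3, MeOH) comes back to the route at 18.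

Further compounds
F1 | step 9 | (3S,5S,6R)-6-[(2S)-but-3-en-2-yl]-5-[(4-methoxybenzyl)oxy]-3-methyloxan-2-one | COc1ccc(CO[C@H]2C[C@H](C)C(=O)O[C@@H]2[C@@H](C)C=C)cc1
F2 | step 9 | (2S,4S,5R,6S)-1-(3-bromo-2,5-dimethoxyphenyl)-5-hydroxy-4-[(4-methoxybenzyl)oxy]-2,6-dimethyloct-7-en-1-one | C=C[C@H](C)[C@@H](O)[C@@H](OCc1ccc(OC)cc1)C[C@H](C)C(=O)c1cc(OC)cc(Br)c1OC
F3 | step 11 | (2R,3R,4S,6S,7R)-7-(3-bromo-2,5-dimethoxyphenyl)-3,7-dimethoxy-4-[(4-methoxybenzyl)oxy]-2,6-dimethylheptanal | O=C[C@H](C)[C@@H](OC)[C@@H](OCc1ccc(OC)cc1)C[C@H](C)[C@@H](OC)c1cc(OC)cc(Br)c1OC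
F4 | step 14 | (R)-but-3-yn-2-yl methanesulfonate | C#C[C@@H](C)OS(C)(=O)=O
F5 | step 14 | (3S,4S,5E,7S,8R,9S,11S,12R)-12-(3-bromo-2,5-dimethoxyphenyl)-8,12-dimethoxy-9-[(4-methoxybenzyl)oxy]-3,5,7,11-tetramethyldodec-5-en-1-yn-4-ol | C#C[C@H](C)[C@H](O)/C(C)=C/[C@H](C)[C@@H](OC)[C@@H](OCc1ccc(OC)cc1)C[C@H](C)[C@@H](OC)c1cc(OC)cc(Br)c1OC
F6 | step 14 | (3S,4R,5E,7S,8R,9S,11S,12R)-12-(3-bromo-2,5-dimethoxyphenyl)-8,12-dimethoxy-9-[(4-methoxybenzyl)oxy]-3,5,7,11-tetramethyldodec-5-en-1-yn-4-yl 4-nitrobenzoate | C#C[C@H](C)[C@@H](OC(=O)c1ccc(cc1)[N+](=O)[O-])/C(C)=C/[C@H](C)[C@@H](OC)[C@@H](OCc1ccc(OC)cc1)C[C@H](C)[C@@H](OC)c1cc(OC)cc(Br)c1OC
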